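**Plan**

- Retrosynthesis: in the furanone ring (O1', C2'=O, C3' bonded to flavone C8, C4'–H, C5'Me2) the bonds C4'–C5' and C2'–C3' are cut, together with the acyl C2'–O1' bond. This gives 8-ethynyl-7-methoxyflavone 6, acetone 7 and CO 8. Then C8–C(sp) is cut (back to iodide 3), then O–CH3 and C8–I (back to 7-hydroxyflavone 1).
- Enabling feature: the furanone is a 2-oxacyclopent-3-enone in which C5' carries two identical methyl groups, C4' one hydrogen and C3' the aryl group. Its five ring atoms therefore map exactly onto the two carbons of a terminal aryl alkyne, the C=O of a symmetrical ketone and one CO (formal [2+2+1] adduct).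
- Forward order: rings A, B and C of the flavone are bought intact in 1. C8 is iodinated, O7 is methylated, the ethynyl group is attached by Sonogashira coupling and desilylation, and the furanone ring is made last in one three-component carbonylative cycloaddition.
- Stereochemistry: the target has no stereocentre and its only non-aromatic C=C is endocyclic, so only regiochemistry has to be controlled.

Key step: step 5

**Step 1**
Reactants: 1 7-hydroxyflavone (7-hydroxy-2-phenyl-4H-chromen-4-one)
Product: 2 7-hydroxy-8-iodoflavone
Conditions: NIS (1.05 equiv), DMF, 0 °C to rt, dark
Reagents that add atoms: N-iodosuccinimide (O=C1CCC(=O)N1I)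
Why: Electrophilic aromatic iodination of a phenol, which should go to C8 and not C6 because C8 lies between the hydroxyl-bearing C7 and the O1-bearing C8a and ends the C7–C8 bond of high double-bond character in the benzopyranone.

**Step 2**
Reactants: 2 7-hydroxy-8-iodoflavone
Product: 3 8-iodo-7-methoxyflavone
Conditions: MeI (1.5 equiv), K2CO3 (2 equiv), DMF, rt
Reagents that add atoms: iodomethane (CI)
Why: Williamson ether synthesis (SN2 methylation of the phenoxide), to which the flavone carbonyl and the aryl iodide are inert.

**Step 3**
Reactants: 3 8-iodo-7-methoxyflavone; 4 trimethylsilylacetylene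
Product: 5 7-methoxy-8-[(trimethylsilyl)ethynyl]flavone
Conditions: PdCl2(PPh3)2 (5 mol %), CuI (10 mol %), Et3N–THF 1:1, 60 °C
Reagents that add atoms: none
Why: Sonogashira coupling (oxidative addition of the aryl iodide to zerovalent palladium, transmetalation from the copper acetylide, reductive elimination), in which the reactive iodide should overcome its two ortho substituents and the silyl cap prevents double coupling.

**Step 4**
Reactants: 5 7-methoxy-8-[(trimethylsilyl)ethynyl]flavone
Product: 6 8-ethynyl-7-methoxyflavone
Conditions: K2CO3 (0.2 equiv), MeOH–CH2Cl2 1:1, rt
Reagents that add atoms: none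
Why: Protodesilylation of the C(sp)–Si bond by catalytic methoxide (methanolysis), which should leave the flavone and the aryl methyl ether untouched at room temperature.

**Step 5**
Reactants: 6 8-ethynyl-7-methoxyflavone; 7 acetone; 8 carbon monoxide
Product: 9 8-(5,5-dimethyl-2-oxo-2,5-dihydrofuran-3-yl)-7-methoxyflavone
Conditions: Ni(cod)2 (20 mol %), IMes (20 mol %), acetone–toluene 1:1, CO–N2 1:9 (1 atm), 50 °C, slow addition of 6
Reagents that add atoms: none
Why: Proposed new method: zerovalent nickel bearing the carbene IMes should bind the alkyne of 6 and acetone 7 side-on and couple them oxidatively to a 2-oxanickelacyclopent-4-ene, in which the terminal alkyne carbon is joined to the carbonyl carbon (C4'–C5') and the aryl-bearing carbon sits on nickel; CO 8 then inserts into this Ni–C(sp2) bond (C2'–C3') and C(acyl)–O reductive elimination releases 9 and zerovalent nickel, so that the unfavourable ketone coupling is drained by irreversible carbonylation. The closest known reaction type is the nickel-catalysed [2+2+1] carbonylative cycloaddition of alkynes, imines and CO to unsaturated γ-lactams (aza-Pauson–Khand type), supported by the hetero-Pauson–Khand cyclocarbonylation of alkynyl aldehydes to butenolides and by nickel–carbene-catalysed couplings of alkynes with ketones; new is the intermolecular use of an unactivated ketone. The furanone ring is closed as a formal [2+2+1] cycloaddition, its last bond (C2'–O1') by reductive elimination from a six-membered acylnickel alkoxide. No stereocentre is formed, because C5' receives two identical methyl groups. The step needs regioselectivity (ketone carbon to the terminal CH, CO to the aryl-bearing carbon) and chemoselectivity (acetone instead of a second alkyne or the flavone C4 carbonyl): the first is secured by the unsubstituted alkyne terminus and by the preference of the aryl-substituted carbon for the position next to nickel, the second by acetone as cosolvent in large excess, slow addition of 6, a low CO pressure and the shielding of the alkyne by the C7 methoxy group and O1 of ring C.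

**Compound list**

1 | 7-hydroxyflavone (7-hydroxy-2-phenyl-4H-chromen-4-one) | O=c1cc(-c2ccccc2)oc2cc(O)ccc12 | starting material
2 | 7-hydroxy-8-iodoflavone | O=c1cc(-c2ccccc2)oc2c(I)c(O)ccc12 | intermediate
3 | 8-iodo-7-methoxyflavone | COc1ccc2c(=O)cc(-c3ccccc3)oc2c1I | intermediate
4 | trimethylsilylacetylene | C#C[Si](C)(C)C | starting material
5 | 7-methoxy-8-[(trimethylsilyl)ethynyl]flavone | COc1ccc2c(=O)cc(-c3ccccc3)oc2c1C#C[Si](C)(C)C | intermediate
6 | 8-ethynyl-7-methoxyflavone | COc1ccc2c(=O)cc(-c3ccccc3)oc2c1C#C | intermediate
7 | acetone | CC(C)=O | starting material
8 | carbon monoxide | [C-]#[O+] | starting material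
9 | 8-(5,5-dimethyl-2-oxo-2,5-dihydrofuran-3-yl)-7-methoxyflavone | COc1ccc2c(=O)cc(-c3ccccc3)oc2c1C1=CC(C)(C)OC1=O | target

**Totals and risks**

Total step count: 5. Longest linear sequence: 5 steps (1 → 2 → 3 → 5 → 6 → 9).

Steps most likely to fail:

Step 5 (proposed new method). Oligomerisation of the terminal alkyne on zerovalent nickel may outrun the oxidative coupling with the weakly electrophilic ketone, and CO may saturate the metal before the nickelacycle forms. The fallback uses known chemistry and sets out from 3. Sonogashira coupling of 3 with 2-methylbut-3-yn-2-ol (PdCl2(PPh3)2, CuI, Et3N, 60 °C) should give 8-(3-hydroxy-3-methylbut-1-yn-1-yl)-7-methoxyflavone F1. Palladium-catalysed cyclocarbonylation of this tertiary alkynol (Pd2(dba)3, dppb, CO/H2, CH2Cl2, 95 °C) should then close the furanone ring, with CO attached at the aryl-bearing carbon, and come back to the route at 9.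

Step 1. Regiocontrol may be lost (attack at C6) and iodination may run on to the 6,8-diiodide. The fallback sets out from 1 and avoids halogenation. A Duff formylation (hexamethylenetetramine, AcOH, 100 °C, then aqueous HCl), which delivers the formyl group ortho to the phenol at C8, should give 7-hydroxy-4-oxo-2-phenyl-4H-chromene-8-carbaldehyde F2. O-Methylation (MeI, K2CO3, DMF) should give 7-methoxy-4-oxo-2-phenyl-4H-chromene-8-carbaldehyde F3. Seyferth–Gilbert homologation with dimethyl (1-diazo-2-oxopropyl)phosphonate (K2CO3, MeOH, rt) should then convert the aldehyde into the terminal alkyne and come back to the route at 6.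

Step 3. Oxidative addition and transmetalation at the doubly ortho-substituted iodide may be slow, so that copper-mediated oxidative dimerisation of 4 and reductive loss of iodine from 3 take over. The fallback sets out from 3 and is copper-free. A Stille coupling with tributyl(ethynyl)stannane (Pd(PPh3)4, toluene, 100 °C) should give the free alkyne directly and come back to the route at 6, skipping 5. It makes no compound outside the list (F0).

**Further compounds**

F1 | step 5 | 8-(3-hydroxy-3-methylbut-1-yn-1-yl)-7-methoxyflavone | COc1ccc2c(=O)cc(-c3ccccc3)oc2c1C#CC(C)(C)O
F2 | step 1 | 7-hydroxy-4-oxo-2-phenyl-4H-chromene-8-carbaldehyde | O=Cc1c(O)ccc2c(=O)cc(-c3ccccc3)oc12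
F3 | step 1 | 7-methoxy-4-oxo-2-phenyl-4H-chromene-8-carbaldehyde | COc1ccc2c(=O)cc(-c3ccccc3)oc2c1C=O
F0 | step 3 | none | none
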